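**Strategy.** Ring A (the enolised acyl-triketone carbocycle) is built last, onto a caryophyllene-fused dihydropyran. Ring A hides a β-alkoxyacrylate: the enol carbon, the fusion carbon bearing the CH2, the fusion carbon bearing the pyran oxygen and the CMe2 carbon. The γ-anion of the corresponding methyl 2-isopropyl-dihydropyran-3-carboxylate adds through its CMe2 carbon to an (S)-configured ethoxyethynyl sec-butyl ketone, an acylketene equivalent supplying the ring ketone carbon and the acyl-bearing carbon, and the allenolate closes onto the ester. One Michael–Dieckmann annulation thus forms the CMe2–C(=O) and C(acyl)–C(OH) bonds; hydrolytic work-up gives the target. The pyran ester arises from (−)-β-caryophyllene by a domino Knoevenagel/hetero-Diels–Alder reaction.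

Key step: step 4

Conventions: ring A = carbocyclic triketone ring, ring B = dihydropyran, ring C = nine-membered ring, ring D = cyclobutane. Terpenoid carbons carry caryophyllane numbers: C1 and C9 are the cyclobutane fusion carbons, C4 the methyl-bearing carbon bonded to the ring-B oxygen, C5 its CH neighbour, C8 the methylidene-bearing carbon.

Remark on the chemistry: ring A of 13 is an enolised 2-acyl-1,3-dione whose enol tautomers interconvert; it is written as the tautomer of the target SMILES.

**Step 1**
Reactants: 1 (S)-2-methylbutanoic acid
Product: 3 (S)-N-methoxy-N,2-dimethylbutanamide, via acyl imidazolide 2 (not isolated)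
Conditions: CDI, CH2Cl2, 0 °C → rt; then MeNHOMe·HCl, rt
Reagents that add atoms: 1,1'-carbonyldiimidazole, O=C(n1ccnc1)n1ccnc1 (imidazolyl group of 2); N,O-dimethylhydroxylamine hydrochloride, CNOC.Cl
Why: Amide formation through the acyl imidazolide (CDI activation) uses no base strong enough to enolise the α-stereocentre, so the (S)-configuration should be retained.

**Step 2**
Reactants: 3 (S)-N-methoxy-N,2-dimethylbutanamide; 4 ethoxyacetylene
Product: 6 (S)-1-ethoxy-4-methylhex-1-yn-3-one, via lithium ethoxyacetylide 5 (not isolated)
Conditions: 4, n-BuLi, THF, −78 °C; then 3, −78 → 0 °C; inverse quench into cold 1 M HCl–Et2O; used promptly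
Reagents that add atoms: n-BuLi, [Li]CCCC (lithium of 5)
Why: Weinreb ketone synthesis, in which the weakly basic acetylide adds once to give a chelated tetrahedral intermediate that collapses to the ynone only on the cold acidic quench; the quench also protonates the liberated amine so that it cannot add to the ynone, and the α-stereocentre is untouched.

**Step 3**
Reactants: 7 (−)-β-caryophyllene; 8 methyl 4-methyl-3-oxopentanoate
Product: 10 methyl 2-isopropyl-5,6-dihydro-4H-pyran-3-carboxylate fused to the caryophyllane (ring oxygen on C4, ring CH2 on C5; (1R,4R,5S,9S); 4-methyl and 5-H anti; 8-methylidene intact), via methylene keto ester 9 (not isolated)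
Conditions: (CH2O)n, piperidinium acetate (10 mol %), 4 Å MS, toluene, 80 °C, sealed tube; 8 added slowly to excess 7; chromatography
Reagents that add atoms: paraformaldehyde as formaldehyde, C=O
Why: In this domino Knoevenagel/inverse-electron-demand oxa-Diels–Alder reaction, 9 should react through its ketone-containing 1-oxadiene with the strained trans endocyclic alkene of 7, oxygen bonding to the methyl-bearing carbon; the addition is suprafacial (4-methyl and 5-H anti, rings B and C trans-fused) and should occur on the exposed face of the dominant conformers of 7, the face epoxidised in natural caryophyllene oxide, which sets C4 as R and C5 as S, the minor face isomer being removed by chromatography.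

**Step 4**
Reactants: 10 caryophyllane-fused methyl 2-isopropyl-dihydropyran-3-carboxylate; 6 (S)-1-ethoxy-4-methylhex-1-yn-3-one
Product: 13 target (ring A: 3-hydroxy-6,6-dimethyl-2-[(S)-2-methylbutanoyl]cyclohexa-2,4-dien-1-one, its C4 bonded to the CH2 and its C5 to the oxygen of ring B; caryophyllane part (1R,4R,5S,9S)), via lithium dienolate 11 (not isolated), via ethyl enol ether 12 (not isolated)
Conditions: LiN(iPr)2 (1.05 equiv), THF–DMPU, −78 → −40 °C; then 6, −78 → 0 °C; then aq LiOH, MeOH, rt; cold 1 M HCl to pH 3
Reagents that add atoms: LiN(iPr)2, [Li+].CC(C)[N-]C(C)C (lithium of 11); water, O, delivered as aqueous LiOH, [Li+].[OH-] (oxygen of the ring-A ketone next to CMe2)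
Why: Deprotonation of 10 at the isopropyl methine, its only acidic C–H (γ to the ester through the ring-B enol ether and held syn to the ester by the ring), should give the extended dienolate 11, whose γ-carbon adds in Michael fashion to the ethoxy-bearing alkyne carbon of 6; the β-ethoxy allenolate then acylates itself on the neighbouring methyl ester (Dieckmann), so the CMe2–C(OEt) bond and the C(acyl)–C(=O) bond of ring A form in one anionic [4+2] annulation. The closest known reaction type is the Michael–Dieckmann (Staunton–Weinreb) annulation of ortho-toluate and β-alkoxycrotonate γ-anions with unsaturated ketones and β-alkoxy-unsaturated lactones. Ring A closes by 6-exo-trig attack of the central allenolate carbon on the ester carbonyl, the former alkyne ending as the endocyclic tetrasubstituted enol ether double bond of 12. No stereocentre is created (the new quaternary carbon carries two methyl groups); the four terpenoid centres are remote, and the (S)-centre is exposed only to the LiOMe released on ring closure, because the amide base is consumed before 6 is added. The step needs γ- over α-attack and 1,4- over 1,2-addition: the α-carbon is a fully substituted ring carbon whose adduct could not cyclise, the carbonyl of 6 is shielded by the sec-butyl group and deactivated as an alkynylogous ester, and an aldolate can revert whereas the Dieckmann closure cannot. Hydroxide then replaces the ethoxy group of 12 by addition–elimination at the doubly activated carbon, which should be faster than attack on the singly activated enol ether of ring B, and the resulting triketonate resists further attack and epimerisation.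

**Compound list**
1 | (S)-2-methylbutanoic acid | CC[C@H](C)C(=O)O | starting material
2 | (S)-1-(imidazol-1-yl)-2-methylbutan-1-one (acyl imidazolide) | CC[C@H](C)C(=O)n1ccnc1 | intermediate
3 | (S)-N-methoxy-N,2-dimethylbutanamide | CC[C@H](C)C(=O)N(C)OC | intermediate
4 | ethoxyacetylene | CCOC#C | starting material
5 | lithium ethoxyacetylide | [Li+].[C-]#COCC | intermediate
6 | (S)-1-ethoxy-4-methylhex-1-yn-3-one | CCOC#CC(=O)[C@@H](C)CC | intermediate
7 | (−)-β-caryophyllene, (1R,9S,4E) | C=C1CC/C=C(\C)CC[C@@H]2[C@@H]1CC2(C)C | starting material
8 | methyl 4-methyl-3-oxopentanoate | COC(=O)CC(=O)C(C)C | starting material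
9 | methyl 4-methyl-2-methylidene-3-oxopentanoate | C=C(C(=O)OC)C(=O)C(C)C | intermediate
10 | caryophyllane-fused methyl 2-isopropyl-5,6-dihydro-4H-pyran-3-carboxylate, (1R,4R,5S,9S) | C=C1CC[C@H]2CC(C(=O)OC)=C(C(C)C)O[C@]2(C)CC[C@@H]2[C@@H]1CC2(C)C | intermediate
11 | lithium dienolate of 10 (ester enolate exocyclic on ring B, isopropylidene on the O-bearing carbon) | C=C1CC[C@H]2CC(=C([O-])OC)C(=C(C)C)O[C@]2(C)CC[C@@H]2[C@@H]1CC2(C)C.[Li+] | intermediate
12 | ethyl enol ether of 13 (ring A: 3-ethoxy-4,4-dimethyl-2-[(S)-2-methylbutanoyl]cyclohexa-2,5-dien-1-one fused at C5–C6 to ring B) | C=C1CC[C@H]2CC3=C(O[C@]2(C)CC[C@@H]2[C@@H]1CC2(C)C)C(C)(C)C(OCC)=C(C(=O)[C@@H](C)CC)C3=O | intermediate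
13 | target, CNP0591516.2 | C=C1CC[C@H]2CC3=C(O[C@]2(C)CC[C@@H]2[C@@H]1CC2(C)C)C(C)(C)C(=O)C(C(=O)[C@@H](C)CC)=C3O | target

**Totals.** Total step count: 4. Longest linear sequence: 3 steps (steps 1, 2, 4).

**Steps most likely to fail**

1. Step 4. The tertiary γ-C–H may be removed incompletely. The dienolate may attack through its α-carbon or at the carbonyl of 6, or simply take a proton from 6. Liberated LiOMe may erode the (S)-centre before hydrolysis. The fallback is a neutral cycloaddition that sets out from 10 and 3 and returns at 13. Deprotonation of 10 with LiN(iPr)2 under internal quench with Me3SiCl (THF, −78 °C) should give the silyl ketene acetal diene F1, a 1,1,3-trioxygenated diene held s-cis by ring B. Separately, 3 is treated with lithium chloroacetylide F2 (from (Z)-1,2-dichloroethene and MeLi) to give (S)-1-chloro-4-methylhex-1-yn-3-one F3. Diels–Alder reaction of F1 with F3 in toluene at room temperature should join the CMe2 terminus to the chlorine-bearing carbon and give the cycloadduct F4. On work-up F4 loses MeOSiMe3 to give the chlorodienone F5. Aqueous LiOH then replaces chloride by addition–elimination to give 13.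

2. Step 3. The transient methylene keto ester 9 may be consumed by Michael addition of 8 or by self-dimerisation faster than it adds to the unactivated alkene, and facial discrimination between the conformers of 7 may be modest. The fallback sets out from 8 and returns at 10. Compound 8 is first converted with paraformaldehyde and BF3·OEt2 into the isolable methyl 6-isopropyl-4H-1,3-dioxine-5-carboxylate F6. Heating F6 with 7 in toluene (110–140 °C) should release 9 slowly by retro-hetero-Diels–Alder loss of formaldehyde, in the absence of amine and of free 8, so that cycloaddition to 7 gives 10.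

3. Step 2. The ynol ether may hydrate during the protic quench, the liberated amine may add to the ynone, and the strongly basic medium may partly enolise the α-centre. The fallback sets out from 1 (and uses 5) and returns at 6. Acid 1 is converted with oxalyl chloride and catalytic DMF into (S)-2-methylbutanoyl chloride F7. Intermediate 5 is stannylated with Bu3SnCl to give tributyl(ethoxyethynyl)stannane F8. Acyl Stille coupling of F7 with F8 (PdCl2(PPh3)2 catalyst, toluene, 60 °C, non-aqueous KF work-up) should give 6 under neutral conditions.

**Further compounds**
F1 | step 4 | silyl ketene acetal diene from 10 (methoxy(trimethylsilyloxy)methylidene and isopropylidene on ring B) | C=C1CC[C@H]2CC(=C(OC)O[Si](C)(C)C)C(=C(C)C)O[C@]2(C)CC[C@@H]2[C@@H]1CC2(C)C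
F2 | step 4 | lithium chloroacetylide | [Li+].[C-]#CCl
F3 | step 4 | (S)-1-chloro-4-methylhex-1-yn-3-one | ClC#CC(=O)[C@@H](C)CC
F4 | step 4 | Diels–Alder cycloadduct (ring A with chloroalkene and methoxy trimethylsilyloxy ketal carbon) | C=C1CC[C@H]2CC3=C(O[C@]2(C)CC[C@@H]2[C@@H]1CC2(C)C)C(C)(C)C(Cl)=C(C(=O)[C@@H](C)CC)C3(OC)O[Si](C)(C)C
F5 | step 4 | chlorodienone (ring A: 3-chloro-4,4-dimethyl-2-[(S)-2-methylbutanoyl]cyclohexa-2,5-dien-1-one fused to ring B) | C=C1CC[C@H]2CC3=C(O[C@]2(C)CC[C@@H]2[C@@H]1CC2(C)C)C(C)(C)C(Cl)=C(C(=O)[C@@H](C)CC)C3=O
F6 | step 3 | methyl 6-isopropyl-4H-1,3-dioxine-5-carboxylate | COC(=O)C1=C(C(C)C)OCOC1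
F7 | step 2 | (S)-2-methylbutanoyl chloride | CC[C@H](C)C(=O)Cl
F8 | step 2 | tributyl(ethoxyethynyl)stannane | CCOC#C[Sn](CCCC)(CCCC)CCCC
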